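**Strategy.** Ring A (C1–C5 and C10 in eudesmane numbering) is closed last, at C2–C3, by a bromine atom-transfer radical cyclisation. The step exploits the vicinal placement of the C1 bromine and the C2–C3 bond and the position of C3 next to C4: a C3 radical α to a C4 ketone (the masked methylidene carbon) adds 6-endo to the C2 terminus of a C10 vinyl group, and the C1 radical takes the bromine back. Ring A, the C2–C3 bond and the neopentylic C1–Br stereocentre thus arise in one isomerisation. The precursor is a ring B cyclohexane from (R)-carvone bearing a bromoacetyl and a silyloxy group at C5 and a vinyl group at C10.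

Key step: step 9

Remark: positions are cited in eudesmane numbering (C1 = CHBr, C4 = methylidene-bearing carbon, C5 = carbinol carbon, C7 = side-chain carbon, C10 = methyl-bearing carbon; ring A = C1–C5/C10, ring B = C5–C10). The ligand sense in step 2 is assigned by analogy with the parent 2-methylcyclohexanone case.

**Step 1**
Reactants: 1 (R)-(−)-carvone
Product: 3 prop-2-en-1-yl (5R)-2-methyl-5-(prop-1-en-2-yl)cyclohex-1-en-1-yl carbonate, via lithium enolate 2 (not isolated)
Conditions: LiBH(s-Bu)3 (1.05 equiv), THF, −78 °C; then allyl chloroformate, −78 → 0 °C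
Reagents that add atoms: allyl chloroformate, C=CCOC(=O)Cl
Why: Conjugate reduction of the enone by the hindered borohydride should give the enolate of the methyl-bearing carbon regiospecifically, and O-acylation by the chloroformate traps it as the tetrasubstituted enol carbonate without touching the C7 stereocentre (conjugate reduction–enolate trapping).

**Step 2**
Reactants: 3 allyl enol carbonate
Product: 4 (2S,5R)-2-methyl-2-(prop-2-en-1-yl)-5-(prop-1-en-2-yl)cyclohexan-1-one
Conditions: Pd2(dba)3 (2.5 mol %), (S)-t-BuPHOX [(S)-4-tert-butyl-2-(2-diphenylphosphinophenyl)-4,5-dihydrooxazole] (6.5 mol %), toluene, 30 °C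
Reagents that add atoms: none
Why: Decarboxylative asymmetric allylic alkylation (Tsuji allylation): zerovalent palladium ionises the allyl carbonate, CO2 is lost and the enolate is allylated at the methyl-bearing carbon, the (S)-ligand being chosen to deliver the allyl group trans to the isopropenyl group and so set C10 (2S) against the modest substrate bias.

**Step 3**
Reactants: 4 allyl ketone
Product: 6 (2S,5R)-2-ethenyl-2-methyl-5-(prop-1-en-2-yl)cyclohexan-1-one, via propenyl ketone 5 (not isolated)
Conditions: RuHCl(CO)(PPh3)3 (3 mol %), toluene, 80 °C; then, in the same vessel, second-generation Hoveyda–Grubbs catalyst RuCl2(H2IMes)(=CH-2-(i-PrO)C6H4) (5 mol %), ethylene (5 bar), 40 °C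
Reagents that add atoms: ethylene, C=C
Why: Ruthenium hydride-catalysed isomerisation moves the monosubstituted double bond by the one position that the quaternary carbon allows, and ethenolysis (cross-metathesis with ethylene) of the resulting propenyl group leaves the vinyl group, the isopropenyl group undergoing only degenerate exchange and no stereocentre being touched.

**Step 4**
Reactants: 6 vinyl ketone
Product: 8 (3R,6S)-6-ethenyl-6-methyl-3-(prop-1-en-2-yl)cyclohex-1-en-1-yl trifluoromethanesulfonate, via potassium enolate 7 (not isolated)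
Conditions: KN(SiMe3)2, THF, −78 °C; then PhNTf2, −78 → 0 °C
Reagents that add atoms: N-phenylbis(trifluoromethanesulfonimide), O=S(=O)(N(c1ccccc1)S(=O)(=O)C(F)(F)F)C(F)(F)F
Why: The ketone can enolise only toward C6, and O-triflation of the potassium enolate by the N-phenyl triflimide should give the enol triflate (enol triflate formation).

**Step 5**
Reactants: 8 enol triflate
Product: 10 1-[(3R,6S)-6-ethenyl-6-methyl-3-(prop-1-en-2-yl)cyclohex-1-en-1-yl]ethan-1-one, via ethoxydiene 9 (not isolated)
Conditions: tributyl(1-ethoxyvinyl)stannane, Pd(PPh3)4 (5 mol %), LiCl, CuI (10 mol %), dioxane, 90 °C; then 1 M HCl, THF, 0 °C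
Reagents that add atoms: tributyl(1-ethoxyvinyl)stannane, CCCC[Sn](CCCC)(CCCC)C(=C)OCC; water, O
Why: Stille coupling of the enol triflate with the acyl-anion-equivalent stannane (LiCl and CuI assist the hindered transmetalation) gives a 2-ethoxydiene whose enol ether is hydrolysed by dilute acid to the methyl enone; no stereocentre is formed.

**Step 6**
Reactants: 10 enone
Product: 11 {1-[(2S,5R)-2-ethenyl-2-methyl-5-(prop-1-en-2-yl)cyclohexylidene]ethoxy}dimethyl(phenyl)silane (E/Z mixture)
Conditions: [(Ph3P)CuH]6 (3 mol %), PhMe2SiH (1.5 equiv), toluene, 25 °C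
Reagents that add atoms: dimethylphenylsilane, C[SiH](C)c1ccccc1
Why: Copper hydride-catalysed 1,4-hydrosilylation delivers hydride to C6 and silylates the resulting copper enolate, which fixes the enol ether at C5=C4 while the isolated vinyl and isopropenyl groups are inert to copper hydride.

**Step 7**
Reactants: 11 silyl enol ether
Product: 13 1-[(1S,2S,5R)-1-{[dimethyl(phenyl)silyl]oxy}-2-ethenyl-2-methyl-5-(prop-1-en-2-yl)cyclohexyl]ethan-1-one, via silyloxy epoxide 12 (not isolated)
Conditions: m-CPBA (1.0 equiv), NaHCO3, CH2Cl2, −20 → 25 °C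
Reagents that add atoms: 3-chloroperoxybenzoic acid, OOC(=O)c1cccc(Cl)c1
Why: Rubottom oxidation: the electron-rich silyl enol ether is epoxidised far faster than the other alkenes, the peracid attacking C5 axially on the face anti to the axial C10 methyl group of the chair that keeps the isopropenyl group equatorial, and 1,4-silyl migration in the silyloxy epoxide gives the α-silyloxy ketone with the C5 oxygen trans to the C10 methyl group (1S).

**Step 8**
Reactants: 13 α-silyloxy methyl ketone
Product: 15 2-bromo-1-[(1S,2S,5R)-1-{[dimethyl(phenyl)silyl]oxy}-2-ethenyl-2-methyl-5-(prop-1-en-2-yl)cyclohexyl]ethan-1-one, via trimethylsilyl enol ether 14 (not isolated)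
Conditions: Me3SiOTf, Et3N, CH2Cl2, 0 °C; then N-bromosuccinimide, THF, −78 °C
Reagents that add atoms: N-bromosuccinimide, O=C1CCC(=O)N1Br; trimethylsilyl triflate, C[Si](C)(C)OS(=O)(=O)C(F)(F)F (its atoms stay only in 14)
Why: Soft enolisation can occur only at the methyl group because C5 is fully substituted, and electrophilic bromination of the trimethylsilyl enol ether by N-bromosuccinimide at low temperature is much faster than any reaction of the isolated alkenes (α-bromination via a silyl enol ether).

**Step 9**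
Reactants: 15 bromomethyl ketone
Product: 16 (4R,4aR,7R,8aS)-4-bromo-8a-{[dimethyl(phenyl)silyl]oxy}-4a-methyl-7-(prop-1-en-2-yl)octahydronaphthalen-1(2H)-one
Conditions: [Cu(dap)2]Cl (2 mol %; dap = 2,9-bis(4-methoxyphenyl)-1,10-phenanthroline), 530 nm LEDs, degassed MeCN (0.01 M), 25 °C
Reagents that add atoms: none
Why: The photoexcited monovalent copper complex abstracts bromine from 15 to give the electrophilic C3 radical α to the C4 ketone, which adds to the C2 terminus of the C10 vinyl group; the secondary C1 radical then takes bromine back from the bromo–divalent copper complex (or from a second molecule of 15), so the step is a net isomerisation. The closest known reaction type is the halogen atom-transfer radical cyclisation of α-halo ketones (Kharasch-type). Ring A closes in the 6-endo-trig mode, the normal preference of radicals that carry the carbonyl group inside the forming ring, which here also avoids a strained trans-fused cyclopentanone; both reacting arms are equatorial on the ring B chair, so the C5/C10 relationship is carried into a trans-decalin. The new C1 stereocentre is set in the bromine transfer: the α lobe of the C1 radical is 1,3-diaxial to the bulky C5 silyloxy group, so the halogen donor should approach the β lobe and place bromine equatorial, cis to the C10 methyl group (C1 R). The step needs 6-endo over 5-exo closure, cyclisation faster than intermolecular addition to an isopropenyl group (secured by dilution and the proximity of the two arms) and bromine transfer faster than reduction or oxidation of the C1 radical (secured by inner-sphere delivery from copper).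

**Step 10**
Reactants: 16 bromodecalone
Product: 17 {[(1R,4aR,6R,8aR)-1-bromo-8a-methyl-4-methylidene-6-(prop-1-en-2-yl)decahydronaphthalen-4a-yl]oxy}dimethyl(phenyl)silane
Conditions: Cp2TiMe2 (3 equiv), toluene, 70 °C, dark
Reagents that add atoms: dimethyltitanocene, C[Ti](C)(C1C=CC=C1)C1C=CC=C1
Why: Petasis methylenation: the titanocene methylidene formed on heating adds to the hindered ketone and the oxatitanacyclobutane collapses to the methylidene, the non-basic conditions avoiding enolisation toward C3 (which could displace the γ-bromide) and epimerisation.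

**Step 11**
Reactants: 17 isopropenyl decalin
Product: 18 {[(1R,4aR,6R,8aR)-1-bromo-8a-methyl-4-methylidene-6-[(1E)-1-(4,4,5,5-tetramethyl-1,3,2-dioxaborolan-2-yl)prop-1-en-2-yl]decahydronaphthalen-4a-yl]oxy}dimethyl(phenyl)silane
Conditions: 4,4,5,5-tetramethyl-2-vinyl-1,3,2-dioxaborolane (5 equiv), second-generation Hoveyda–Grubbs catalyst RuCl2(H2IMes)(=CH-2-(i-PrO)C6H4) (10 mol %), CH2Cl2, 40 °C
Reagents that add atoms: vinylboronic acid pinacol ester, C=CB1OC(C)(C)C(C)(C)O1
Why: Olefin cross-metathesis of the 1,1-disubstituted isopropenyl group with the vinyl boronate should give the trisubstituted alkenyl boronate with boron trans to the ring carbon (E) for steric reasons in the metallacyclobutane, while the C4 methylidene group, flanked by the quaternary silyloxy-bearing C5, should stay a spectator.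

**Step 12**
Reactants: 19 2-methylbut-1-en-3-yne
Product: 21 (1E)-1-iodo-3-methylbuta-1,3-diene, via alkenylzirconocene chloride 20 (not isolated)
Conditions: Cp2Zr(H)Cl, THF, 25 °C; then I2, 0 °C, dark
Reagents that add atoms: iodine, II
Why: Hydrozirconation adds Zr–H syn across the terminal alkyne with zirconium at the terminal carbon, and iodinolysis with retention gives the (E)-iododiene (hydrozirconation–iodination).

**Step 13**
Reactants: 18 alkenyl boronate; 21 (1E)-1-iodo-3-methylbuta-1,3-diene
Product: 22 {[(1R,4aR,6R,8aR)-1-bromo-8a-methyl-4-methylidene-6-[(2E,4E)-6-methylhepta-2,4,6-trien-2-yl]decahydronaphthalen-4a-yl]oxy}dimethyl(phenyl)silane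
Conditions: PdCl2(dppf) (5 mol %), K3PO4 (3 equiv), THF/H2O (10:1), 40 °C
Reagents that add atoms: none
Why: Suzuki–Miyaura coupling proceeds with retention of both alkene geometries, and oxidative addition of zerovalent palladium to the alkenyl iodide is far faster than to the hindered secondary alkyl bromide.

**Step 14**
Reactants: 22 silyl ether
Product: 23 (1R,4aR,6R,8aR)-1-bromo-8a-methyl-4-methylidene-6-[(2E,4E)-6-methylhepta-2,4,6-trien-2-yl]decahydronaphthalen-4a-ol (target)
Conditions: Bu4NF (2 equiv), THF, 0 → 25 °C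
Reagents that add atoms: none
Why: Fluoride cleaves the silyl ether under essentially neutral conditions that the tertiary allylic alcohol, the triene and the equatorial neopentylic bromide (no antiperiplanar hydrogen for elimination) should tolerate (fluoride desilylation).

**Compound list**

1 | (R)-(−)-carvone | C=C(C)[C@@H]1CC=C(C)C(=O)C1 | starting material
2 | lithium (5R)-2-methyl-5-(prop-1-en-2-yl)cyclohex-1-en-1-olate | C=C(C)[C@@H]1CCC(C)=C([O-])C1.[Li+] | intermediate
3 | prop-2-en-1-yl (5R)-2-methyl-5-(prop-1-en-2-yl)cyclohex-1-en-1-yl carbonate | C=C(C)[C@@H]1CCC(C)=C(OC(=O)OCC=C)C1 | intermediate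
4 | (2S,5R)-2-methyl-2-(prop-2-en-1-yl)-5-(prop-1-en-2-yl)cyclohexan-1-one | C=C(C)[C@@H]1CC[C@@](C)(CC=C)C(=O)C1 | intermediate
5 | (2S,5R)-2-methyl-2-[(1E)-prop-1-en-1-yl]-5-(prop-1-en-2-yl)cyclohexan-1-one | C=C(C)[C@@H]1CC[C@@](C)(/C=C/C)C(=O)C1 | intermediate
6 | (2S,5R)-2-ethenyl-2-methyl-5-(prop-1-en-2-yl)cyclohexan-1-one | C=C(C)[C@@H]1CC[C@@](C)(C=C)C(=O)C1 | intermediate
7 | potassium (3R,6S)-6-ethenyl-6-methyl-3-(prop-1-en-2-yl)cyclohex-1-en-1-olate | C=C(C)[C@@H]1CC[C@@](C)(C=C)C([O-])=C1.[K+] | intermediate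
8 | (3R,6S)-6-ethenyl-6-methyl-3-(prop-1-en-2-yl)cyclohex-1-en-1-yl trifluoromethanesulfonate | C=C(C)[C@@H]1CC[C@@](C)(C=C)C(OS(=O)(=O)C(F)(F)F)=C1 | intermediate
9 | (3R,6S)-1-(1-ethoxyethenyl)-6-ethenyl-6-methyl-3-(prop-1-en-2-yl)cyclohex-1-ene | C=C(C)[C@@H]1CC[C@@](C)(C=C)C(C(=C)OCC)=C1 | intermediate
10 | 1-[(3R,6S)-6-ethenyl-6-methyl-3-(prop-1-en-2-yl)cyclohex-1-en-1-yl]ethan-1-one | C=C(C)[C@@H]1CC[C@@](C)(C=C)C(C(C)=O)=C1 | intermediate
11 | {1-[(2S,5R)-2-ethenyl-2-methyl-5-(prop-1-en-2-yl)cyclohexylidene]ethoxy}dimethyl(phenyl)silane (E/Z mixture) | C=C(C)[C@@H]1CC[C@@](C)(C=C)C(=C(C)O[Si](C)(C)c2ccccc2)C1 | intermediate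
12 | silyloxy epoxide of 11: 2-{[dimethyl(phenyl)silyl]oxy}-4-ethenyl-2,4-dimethyl-7-(prop-1-en-2-yl)-1-oxaspiro[2.5]octane, spiro C–O bond trans to the C10 methyl group, mixture at the epoxide carbon | C=C(C)[C@@H]1CC[C@@](C)(C=C)[C@@]2(OC2(C)O[Si](C)(C)c3ccccc3)C1 | intermediate
13 | 1-[(1S,2S,5R)-1-{[dimethyl(phenyl)silyl]oxy}-2-ethenyl-2-methyl-5-(prop-1-en-2-yl)cyclohexyl]ethan-1-one | C=C(C)[C@@H]1CC[C@@](C)(C=C)[C@](O[Si](C)(C)c2ccccc2)(C(C)=O)C1 | intermediate
14 | {[(1S,2S,5R)-2-ethenyl-2-methyl-5-(prop-1-en-2-yl)-1-{1-[(trimethylsilyl)oxy]ethenyl}cyclohexyl]oxy}dimethyl(phenyl)silane | C=C(C)[C@@H]1CC[C@@](C)(C=C)[C@](O[Si](C)(C)c2ccccc2)(C(=C)O[Si](C)(C)C)C1 | intermediate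
15 | 2-bromo-1-[(1S,2S,5R)-1-{[dimethyl(phenyl)silyl]oxy}-2-ethenyl-2-methyl-5-(prop-1-en-2-yl)cyclohexyl]ethan-1-one | C=C(C)[C@@H]1CC[C@@](C)(C=C)[C@](O[Si](C)(C)c2ccccc2)(C(=O)CBr)C1 | intermediate
16 | (4R,4aR,7R,8aS)-4-bromo-8a-{[dimethyl(phenyl)silyl]oxy}-4a-methyl-7-(prop-1-en-2-yl)octahydronaphthalen-1(2H)-one | C=C(C)[C@@H]1CC[C@@]2(C)[C@H](Br)CCC(=O)[C@]2(O[Si](C)(C)c3ccccc3)C1 | intermediate
17 | {[(1R,4aR,6R,8aR)-1-bromo-8a-methyl-4-methylidene-6-(prop-1-en-2-yl)decahydronaphthalen-4a-yl]oxy}dimethyl(phenyl)silane | C=C(C)[C@@H]1CC[C@@]2(C)[C@H](Br)CCC(=C)[C@]2(O[Si](C)(C)c3ccccc3)C1 | intermediate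
18 | {[(1R,4aR,6R,8aR)-1-bromo-8a-methyl-4-methylidene-6-[(1E)-1-(4,4,5,5-tetramethyl-1,3,2-dioxaborolan-2-yl)prop-1-en-2-yl]decahydronaphthalen-4a-yl]oxy}dimethyl(phenyl)silane | CC1(C)OB(/C=C(\C)[C@@H]2CC[C@@]3(C)[C@H](Br)CCC(=C)[C@]3(O[Si](C)(C)c4ccccc4)C2)OC1(C)C | intermediate
19 | 2-methylbut-1-en-3-yne | C=C(C)C#C | starting material
20 | chlorobis(cyclopentadienyl)[(1E)-3-methylbuta-1,3-dien-1-yl]zirconium | C=C(C)/C=C/[Zr](Cl)(C1C=CC=C1)C1C=CC=C1 | intermediate
21 | (1E)-1-iodo-3-methylbuta-1,3-diene | C=C(C)/C=C/I | intermediate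
22 | {[(1R,4aR,6R,8aR)-1-bromo-8a-methyl-4-methylidene-6-[(2E,4E)-6-methylhepta-2,4,6-trien-2-yl]decahydronaphthalen-4a-yl]oxy}dimethyl(phenyl)silane | C=C(C)/C=C/C=C(\C)[C@@H]1CC[C@@]2(C)[C@H](Br)CCC(=C)[C@]2(O[Si](C)(C)c3ccccc3)C1 | intermediate
23 | (1R,4aR,6R,8aR)-1-bromo-8a-methyl-4-methylidene-6-[(2E,4E)-6-methylhepta-2,4,6-trien-2-yl]decahydronaphthalen-4a-ol | C=C(C)/C=C/C=C(\C)[C@@H]1CC[C@@]2(C)[C@H](Br)CCC(=C)[C@]2(O)C1 | target

**Totals.** Total step count: 14. Longest linear sequence: 13 steps (steps 1–11, 13, 14); step 12 prepares the coupling partner.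

**Steps most likely to fail**

1. Step 9 (key step). Bromine transfer to the cyclised C1 radical may be too slow to outrun its reduction, its oxidation or its addition to an isopropenyl group of a second molecule, and delivery on the α face may compete. The fallback sets out from 15 and comes back at 16. Displacement of the bromide of 15 with potassium O-ethyl xanthate (acetone, 0 °C) should give the S-(2-oxoalkyl) O-ethyl dithiocarbonate F1. Its degenerative xanthate-transfer cyclisation (dilauroyl peroxide, 1,2-dichloroethane, reflux), a robust chain process for 6-endo closures of α-keto radicals, should give the ring-closed C1 dithiocarbonate F2 as a mixture of C1 epimers. Radical exchange of the xanthate for bromine with ethyl 2-bromo-2-methylpropanoate (dilauroyl peroxide, chlorobenzene, reflux) regenerates the C1 radical in the closed decalin. A small bromine donor should again approach anti to the axial silyloxy group, which returns 16.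

2. Step 11. Metathesis may initiate sluggishly at the α-branched 1,1-disubstituted alkene, the catalyst may decay before turnover, the C4 methylidene may be engaged, or E selectivity may be incomplete. The fallback sets out from 17 and comes back at 18. Osmium-catalysed dihydroxylation of the more accessible isopropenyl group with in situ periodate cleavage (OsO4 cat., NaIO4, 2,6-lutidine, dioxane/H2O; Lemieux–Johnson oxidation) should pass through the diol F3 to the methyl ketone F4. Boron–Wittig olefination of F4 with lithiated bis(pinacolato)borylmethane (CH2(Bpin)2, lithium 2,2,6,6-tetramethylpiperidide, THF, −78 → 25 °C) should then give the trisubstituted alkenyl boronate 18 with boron anti to the ring carbon.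

3. Step 2. The substrate's own preference for allylation cis to the isopropenyl group may erode catalyst control (mismatched double stereodifferentiation). The fallback sets out from 1 and comes back at 6, bypassing steps 1–3. Conjugate reduction of 1 (LiBH(s-Bu)3, THF, −78 °C; aqueous NH4Cl) gives dihydrocarvone F5. Condensation with (R)-1-phenylethylamine (toluene, reflux, water removal) gives the imine F6. Its chiral-imine Michael addition to methyl acrylate through the more substituted secondary enamine, followed by aqueous acetic acid, should give the keto ester F7 with the new chain trans to the isopropenyl group under reagent control. Saponification (LiOH, THF/H2O) gives the keto acid F8. Oxidative decarboxylation (Pb(OAc)4, Cu(OAc)2 cat., pyridine, benzene, 80 °C) converts the propanoic acid chain into the vinyl group of 6.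

**Further compounds**

F1 | step 9 | O-ethyl S-{2-[(1S,2S,5R)-1-{[dimethyl(phenyl)silyl]oxy}-2-ethenyl-2-methyl-5-(prop-1-en-2-yl)cyclohexyl]-2-oxoethyl} carbonodithioate | C=C(C)[C@@H]1CC[C@@](C)(C=C)[C@](O[Si](C)(C)c2ccccc2)(C(=O)CSC(=S)OCC)C1
F2 | step 9 | S-[(4aR,7R,8aS)-8a-{[dimethyl(phenyl)silyl]oxy}-4a-methyl-1-oxo-7-(prop-1-en-2-yl)decahydronaphthalen-4-yl] O-ethyl carbonodithioate (C4 epimers) | C=C(C)[C@@H]1CC[C@@]2(C)C(SC(=S)OCC)CCC(=O)[C@]2(O[Si](C)(C)c3ccccc3)C1
F3 | step 11 | 2-[(2R,4aR,5R,8aR)-5-bromo-8a-{[dimethyl(phenyl)silyl]oxy}-4a-methyl-8-methylidenedecahydronaphthalen-2-yl]propane-1,2-diol (epimers at the carbinol carbon) | OCC(C)(O)[C@@H]1CC[C@@]2(C)[C@H](Br)CCC(=C)[C@]2(O[Si](C)(C)c3ccccc3)C1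
F4 | step 11 | 1-[(2R,4aR,5R,8aR)-5-bromo-8a-{[dimethyl(phenyl)silyl]oxy}-4a-methyl-8-methylidenedecahydronaphthalen-2-yl]ethan-1-one | CC(=O)[C@@H]1CC[C@@]2(C)[C@H](Br)CCC(=C)[C@]2(O[Si](C)(C)c3ccccc3)C1
F5 | step 2 | (5R)-2-methyl-5-(prop-1-en-2-yl)cyclohexan-1-one (dihydrocarvone, C2 epimers) | C=C(C)[C@@H]1CCC(C)C(=O)C1
F6 | step 2 | (5R)-2-methyl-N-[(1R)-1-phenylethyl]-5-(prop-1-en-2-yl)cyclohexan-1-imine | C=C(C)[C@@H]1CCC(C)C(=N[C@H](C)c2ccccc2)C1
F7 | step 2 | methyl 3-[(1S,4R)-1-methyl-2-oxo-4-(prop-1-en-2-yl)cyclohexyl]propanoate | C=C(C)[C@@H]1CC[C@@](C)(CCC(=O)OC)C(=O)C1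
F8 | step 2 | 3-[(1S,4R)-1-methyl-2-oxo-4-(prop-1-en-2-yl)cyclohexyl]propanoic acid | C=C(C)[C@@H]1CC[C@@](C)(CCC(=O)O)C(=O)C1
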